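The data were generated by integration from invented constants.

1. The ratio I go by in the west flask is 40.7, read at 80.0 s: the selectivity factor, the logarithm of the fraction of left-handed substrate left over that of right-handed substrate left, each of its own charge. It is a reading and carries the scatter of 1 percentage point.

| setting | west | flask |
|---|---|---|
| left-handed substrate | 1 mM | 1.0 mM |
| right-handed substrate | 1 mM | 1.0 mM |
| partner | 2 mM | 2.00 mM |
| catalyst | 27 µM | 27 µM |
| added ligand | 27 µM | 27 µM |
| remark | the very flask that is asked about, followed so far |  |
| time |  | 4.0 min |

west run (percent of the left-handed substrate and right-handed substrate together charged)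

| time / s | right-handed substrate / % | left-handed substrate / % |
|---|---|---|
| 10.0 | 48.0 | 25.6 |
| 20.0 | 48.7 | 16.5 |
| 30.0 | 47.3 | 9.3 |
| 40.0 | 47.1 | 8.6 |
| 50.0 | 47.0 | 6.3 |
| 60.0 | 47.8 | 6.8 |
| 80.0 | 47.2 | 4.8 |

(scatter of a reading: 1 percentage point)

- catalyst is single-handed; left-handed substrate and right-handed substrate are mirror images of each other, charged as a racemate, each of them at the stated concentration
- the numbers in the tables scatter with a standard deviation of 1 points

1. whether the excess of right-handed substrate over left-handed substrate among what is left of the two reaches 99 % by 4.0 min (yes / no)
2. the highest excess of right-handed substrate over left-handed substrate among what is left of the two up to 4.0 min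

2. The wanted excess requires left-handed substrate at 0.503 % of right-handed substrate. With my selectivity factor, that falls at 43.8 % right-handed and 0.220 % left-handed substrate, in percent of the two charged together.

3. I treat left-handed substrate in the west run as pseudo-first-order between 20.0 s and 80.0 s, which gives a rate constant, read from scattered readings, of 1.23 min⁻¹. On that estimate I expect it at that level at 3.83 min, narrowly inside the 4.0 min allowed.

4. My decision: I change no charge and leave the west flask running to 4.0 min, not stopping it at 80.0 s.

5. The forecast differs from my reckoning: it says no, with a top excess of 89 %, and it calls the left-handed substrate level that 99 % needs one “which neither reading allows”.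

6. The west flask gives yes: the excess reaches 99 % at 2.97 min, earlier than my time, with 43.8 % right-handed substrate left, and it tops at 99.8 %.

    partner + catalyst + left-handed substrate → catalyst + left-handed product (k = 1.71 × 10⁶ M⁻² s⁻¹)
    partner + catalyst + right-handed substrate → catalyst + right-handed product (k = 42000 M⁻² s⁻¹)
    catalyst ⇌ dormant form (K = 0.480, k = 0.0263 s⁻¹)
    partner → decomposition product (k = 5.39 × 10⁻⁵ s⁻¹)
    catalyst + added ligand ⇌ idle complex (K = 7500 M⁻¹, k = 1.18 × 10⁵ M⁻¹ s⁻¹)

At the start in the west flask, the rate of partner use by the left-handed step over that by the right-handed step is 41, and the selectivity factor from the state at 4.00 min is 40.7. The half-life of left-handed substrate by its step at 0.192 min is 0.24 min, short against the 4.0 min allowed, and at 4.00 min the flask holds 0.10 % of the charged left-handed substrate and 84 % of the charged right-handed substrate.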